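## Structural features

Brassicicene M is a 5-9-5 carbotricycle. Cyclopentane ring A (C2–C6) and cyclopentenone ring C (C10–C14) flank a nine-membered ring B (C1, C2, C6–C12). Rings B and C share C10–C11–C12, so B/C is a bicyclo[6.2.1]undecane with the C10=C14 enone double bond at a bridgehead; ring A is joined to ring B through the exocyclic trisubstituted C1=C2 olefin, with C12 cis to C6. There are six stereocentres: the isolated tertiary carbinol C3 (bearing CH2OMe), the contiguous triad C6(H)–C7(CH3)–C8(OH), and the adjacent fully substituted carbinols C11 and C12, whose hydroxyl groups are trans on ring C. Fragile elements are the tertiary allylic alcohols at C3 and C12, the C12/C13 α-ketol, the C11 hydroxyl β to the C13 ketone (retro-aldol under base) and, in precursors, enol ethers and bridgehead unsaturation. The real difficulty is the nine-membered ring with its olefin geometry and the C6/C7 pair, plus the relay of configuration between the remote C3 centre and the ring C centres. The key step exploits the 1,5-relationship of the C8 oxygen, the C7 methyl and the C1=C2 olefin: C7=C8–O···C1–C2=C6 is the product pattern of a Claisen shift, so ring B is the ring-expanded form of an oxepane (O, C8–C12, C1) fused to ring C.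

## Logic of the disconnections

31 back to 27. No skeletal bond is cut. The protecting-group O–C and O–Si bonds are restored (31 to 30 to 29), the C10=C14 π bond is exchanged for a C13 silyl enol ether with C10 sp3 (29 to 28), and the C8–H bond is removed to give the C8 carbonyl (28 to 27). This reaches a compound with no bridgehead olefin and a C8 ketone, the form a sigmatropic shift delivers. One stereocentre (C8) and all free hydroxyls are removed. Forward, hydride must reach one face of C8 in a medium ring, dehydrosilylation must take the C10 hydrogen and not the isopropyl methine, and deprotection must avoid retro-aldol and ionisation.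

27 back to 26. The C6–C7 bond is cut and C1–O is re-formed; the C8 carbonyl becomes the C7=C8 enol ether. This is the only cut that turns the nine-membered carbocycle into a seven-membered ether and replaces two stereocentres and an olefin geometry by one stereocentre (C1) and one enol ether geometry. Forward, 26 must be the 1S, Z isomer, and the shift must outrun isomerisation or hydrolysis of the enol ether.

26 back to 24 and 25. The C7=C8 bond is cut, giving a lactone carbonyl and a two-carbon alkylidene donor. The enol ether is too labile to carry, and the lactone is robust. Forward, a non-basic, Z-selective alkylidenation of an ester carbonyl is needed in the presence of silyl and MOM ethers.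

24 back to 22. The acyl C8–O bond is cut. Lactonisation replaces a ring-expanding peracid oxidation, which would not spare the C13 silyl enol ether or the ring A olefin. Forward, a bridged seven-membered lactone must close on a hindered secondary alcohol with retention at C1.

22 back to 20 and 6. The C1–C2 bond is cut between the carbinol carbon and ring A. Two enantiopure halves are joined by carbonyl addition, the most reliable way to bond a neopentyl carbon to a hindered alkenyl group. Forward, Felkin-type addition must give 1S, and the C8 carboxyl must be tolerated.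

20 back to 18 and 17. C1 and C8 are reconnected: aldehyde and acid are the two ends of a cleaved C1=C8 enol ether, which comes from the α-chloro ketone. The acyclic cis-1,3 pattern is thus derived from a bicycle in which it is automatic. Forward, enolisation must be regiospecific at C1 (the hindered side); this is secured by the chlorine, because base would enolise the chlorine-free ketone towards C9.

17 back to 15 and 16. The C1–C12 and C9–C10 bonds are cut ([4+3]). One step sets C10 and C12 relative to C11 and places the three-carbon bridge cis to the C11 oxygen. Forward, the oxyallyl cation must add syn to the alkoxy group and with its chlorine-bearing terminus at C12.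

15 back to 7. O–Si bonds (15 to 14), the C13–O bond (14 to 12), the MOM O–C bond (12 to 11), the C11–O bond (11 to 10), the C11–CH3 bond (10 to 9) and the C14–isopropyl bond (9 to 7) are cut in turn. Each step uses the only enolisable position left, so regiochemistry is built in. Forward, the C11 stereocentre must be set by a reagent-controlled hydroxylation.

6 back to 1. The O–CH3 bond (6 to 5), the ester reduction (5 to 4), the enol O–S bond (4 to 3), the O–Si bond (3 to 2) and the C3–O bond (2 to 1) are undone. The ester serves as latent CH2OMe and activates the α-carbon for asymmetric hydroxylation. Forward, a catalytic enantioselective hydroxylation must give the 1R alcohol.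

## Other disconnections considered

Alternative 1: The cut is C2–C3, with the C1=C2 olefin traced back to a C1≡C2 alkyne. Forward, a zerovalent nickel catalyst would join the alkyne and the C3 ketone of ynone A1 in an oxanickelacycle, which a silane cleaves to give A2 with ring A closed, C3 silylated and the olefin set by syn addition.
- In its favour: the olefin geometry follows from the mechanism alone, the halves are joined early by acetylide chemistry, and the reaction runs near room temperature.
- Against it here: α-alkoxy ketones are less proven partners than aldehydes; the alkyne is propargylic to the fully substituted C12 and lies next to the ring C enone, which itself couples with alkynes under such catalysts; C3 would rest on 1,3-induction from C6; and A2 still lacks the C8–C9 bond, so ring B must be closed later end to end.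
- Comparison: on control of the C1=C2 geometry it is the equal of the chosen plan, and on mildness it is the better. Structurally it leaves the medium ring unsolved, whereas the chosen step makes ring B, C6 and C7 together. No saving in steps is expected once ring B and C8 are added.

Alternative 2: The cuts are C10=C14 and C8–C9. Forward, base would condense C14 with the C10 methyl ketone of keto aldehyde A3 to make ring C; the dienolate formed at C9 would then add to the C8 aldehyde to close ring B and give A4.
- In its favour: two rings, the enone and the C8 carbinol arise in one flask with no redox adjustment at C13/C14. Counted from fragment union it is the shortest route, and in step economy it is the better plan; reaching the C8 alcohol directly is also an advantage.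
- Against it here: A3 has competing enolisation sites (the methyl ketone can attack C13), an epimerisable C7 next to the aldehyde, and a dienolate that must react at its γ-carbon; the second aldol is a reversible end-to-end nine-membered closure with no clear control of C8.
- Comparison: both plans end at the same skeleton. Mechanistically the chosen shift is unimolecular, irreversible and stereospecific from a preorganised ring, while the cascade is an equilibrium network; the shorter count is offset by lower confidence in the central step.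

Alternative 3: The cut is C12–C13. Forward, an N-heterocyclic carbene would turn the C13 aldehyde of enal A5 into an acyl anion equivalent that adds to the C12 ring ketone, closing ring C and giving A6.
- In its favour: the α-ketol and the enone appear at final oxidation level, the ring formed is five-membered, the conditions are catalytic and mild, and A6 is two silyl ethers from the target. For the end-game it is the better plan.
- Against it here: the aldehyde is a hindered tetrasubstituted enal, prone to homoenolate or redox pathways; the acceptor is an enone, so conjugate addition competes; C12 would be set by the conformation of the nine-membered ring; and A5 already contains ring B, both olefin geometries and the C6/C7/C8 triad.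
- Comparison: better in oxidation-state economy, equal in mildness. Structurally it solves the easier ring and moves the hard problem into the synthesis of A5; overall length is not expected to be lower.

Key step: step 18

Remark (numbering): C1–C14 are the target's carbon labels, used also for fragments.

Remark (stereochemistry of 26): the enol ether is made and drawn as the 1S epimer, with the cyclopentenyl group on the oxepane face that also carries the C13=C14 bridge. Suprafacial transfer with C12 cis to C6 maps 1S onto 6S; a 1R structure would lead to 6R/7S and would be in error for this target. The six reacting atoms adopt a chair-like array, and only the oxepane ring is boat-like.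

Assumption: the sense of induction in the two reagent-controlled hydroxylations (steps 1 and 8) is taken from the closest enolate models; both antipodes of each chiral agent are available, so the R products are treated as accessible.

## Route

Step 1
Reactants: 1 methyl 2-oxocyclopentane-1-carboxylate
Product: 2 methyl (1R)-1-hydroxy-2-oxocyclopentane-1-carboxylate
Conditions: dihydroquinine (10 mol %), cumene hydroperoxide, toluene, −20 °C
Reagents that add atoms: cumene hydroperoxide, CC(C)(OO)c1ccccc1
Why: Cinchona-catalysed enantioselective α-hydroxylation of a cyclic β-keto ester; the ion-paired enolate is oxidised on one face, and the alkaloid series (quinine or quinidine type) is chosen to give 1R. Optical purity would be raised by crystallisation downstream if needed.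

Step 2
Reactants: 2 methyl (1R)-1-hydroxy-2-oxocyclopentane-1-carboxylate
Product: 3 methyl (1R)-2-oxo-1-(triethylsilyloxy)cyclopentane-1-carboxylate
Conditions: Et3SiOTf, 2,6-lutidine, CH2Cl2, −78 to 0 °C
Reagents that add atoms: triethylsilyl trifluoromethanesulfonate, CC[Si](CC)(CC)OS(=O)(=O)C(F)(F)F
Why: Silyl triflate silylation of a hindered tertiary alcohol; the silyl ether blocks retro-Claisen cleavage of the α-hydroxy β-keto ester in the next step.

Step 3
Reactants: 3 methyl (1R)-2-oxo-1-(triethylsilyloxy)cyclopentane-1-carboxylate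
Product: 4 methyl (1R)-1-(triethylsilyloxy)-2-(trifluoromethylsulfonyloxy)cyclopent-2-ene-1-carboxylate
Conditions: KN(SiMe3)2, THF, −78 °C; PhNTf2, −78 to 0 °C
Reagents that add atoms: N-phenylbis(trifluoromethanesulfonimide), O=S(=O)(N(c1ccccc1)S(=O)(=O)C(F)(F)F)C(F)(F)F
Why: The ketone can enolise only towards the ring CH2 (the other α-carbon is quaternary), so O-sulfonylation of the potassium enolate gives a single enol triflate.

Step 4
Reactants: 4 methyl (1R)-1-(triethylsilyloxy)-2-(trifluoromethylsulfonyloxy)cyclopent-2-ene-1-carboxylate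
Product: 5 (5S)-5-(hydroxymethyl)-5-(triethylsilyloxy)cyclopent-1-en-1-yl trifluoromethanesulfonate
Conditions: iBu2AlH (2.5 equiv), CH2Cl2, −78 to −20 °C; aq. KNaC4H4O6
Reagents that add atoms: none
Why: Hydride reduction of the ester to the primary alcohol; alkenyl triflates and silyl ethers are inert to iBu2AlH at low temperature. The stereocentre is untouched (R to S is a priority change only).

Step 5
Reactants: 5 (5S)-5-(hydroxymethyl)-5-(triethylsilyloxy)cyclopent-1-en-1-yl trifluoromethanesulfonate
Product: 6 (5S)-5-(methoxymethyl)-5-(triethylsilyloxy)cyclopent-1-en-1-yl trifluoromethanesulfonate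
Conditions: Me3OBF4, 1,8-bis(dimethylamino)naphthalene, CH2Cl2, 0 to 23 °C
Reagents that add atoms: trimethyloxonium tetrafluoroborate, C[O+](C)C.F[B-](F)(F)F
Why: O-Methylation with an oxonium salt and a non-nucleophilic base; no alkoxide is formed, so neither 1,4-silyl migration nor attack on the triflate is expected.

Step 6
Reactants: 7 3-ethoxycyclopent-2-en-1-one
Product: 9 3-(propan-2-yl)cyclopent-2-en-1-one, via tertiary allylic carbinol 8 (not isolated)
Conditions: iPrMgCl, THF, 0 °C; then 1 M HCl, 23 °C
Reagents that add atoms: isopropylmagnesium chloride, CC(C)[Mg]Cl; water, O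
Why: Stork–Danheiser sequence: 1,2-addition to the vinylogous ester, then acid hydrolysis with allylic transposition, places the isopropyl group on the enone β-carbon (C14).

Step 7
Reactants: 9 3-(propan-2-yl)cyclopent-2-en-1-one
Product: 10 rac-5-methyl-3-(propan-2-yl)cyclopent-2-en-1-one
Conditions: LiN(iPr)2, THF, −78 °C; MeI, −78 to −20 °C
Reagents that add atoms: iodomethane, CI
Why: Kinetic deprotonation of a 3-alkylcyclopentenone occurs at the α′-carbon (cross-conjugated enolate), so methylation installs the future C11 methyl; the racemic centre is erased in step 8.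

Step 8
Reactants: 10 rac-5-methyl-3-(propan-2-yl)cyclopent-2-en-1-one
Product: 11 (5R)-5-hydroxy-5-methyl-3-(propan-2-yl)cyclopent-2-en-1-one
Conditions: NaN(SiMe3)2, THF, −78 °C; (8,8-dichlorocamphorylsulfonyl)oxaziridine (antipode giving 5R), −78 °C
Reagents that add atoms: (8,8-dichlorocamphorylsulfonyl)oxaziridine, CC1(C)C2CCC13CS(=O)(=O)N4OC34C2(Cl)Cl
Why: Reagent-controlled hydroxylation of the single planar α′-enolate formed from both enantiomers of 10, so C11 is created and not resolved. The flat cross-conjugated enolate resembles 2-alkylindanone enolates, which this reagent class discriminates well.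

Step 9
Reactants: 11 (5R)-5-hydroxy-5-methyl-3-(propan-2-yl)cyclopent-2-en-1-one
Product: 12 (5R)-5-(methoxymethoxy)-5-methyl-3-(propan-2-yl)cyclopent-2-en-1-one
Conditions: MeOCH2Cl, iPr2NEt, Bu4NI (cat.), CH2Cl2, 40 °C
Reagents that add atoms: chloromethyl methyl ether, COCCl
Why: Alkylation of the tertiary α-ketol oxygen; a small alkoxy group is wanted at C11 because it directs the facial course of step 12.

Step 10
Reactants: 12 (5R)-5-(methoxymethoxy)-5-methyl-3-(propan-2-yl)cyclopent-2-en-1-one
Product: 14 (5R)-2-hydroxy-5-(methoxymethoxy)-5-methyl-3-(propan-2-yl)cyclopent-2-en-1-one, via deconjugated ketol 13 (not isolated)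
Conditions: KN(SiMe3)2, THF, −78 °C; 3-phenyl-2-(phenylsulfonyl)oxaziridine, −78 to −40 °C; then Et3N, CH2Cl2, 23 °C
Reagents that add atoms: 3-phenyl-2-(phenylsulfonyl)oxaziridine, O=S(=O)(c1ccccc1)N1OC1c1ccccc1
Why: C5 is now quaternary, so base can remove only a ring γ-proton. The extended enolate is hydroxylated at its α-carbon (C13) by the N-sulfonyloxaziridine, and the β,γ-unsaturated ketol tautomerises into conjugation as the diosphenol.

Step 11
Reactants: 14 (5R)-2-hydroxy-5-(methoxymethoxy)-5-methyl-3-(propan-2-yl)cyclopent-2-en-1-one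
Product: 15 (5R)-1,2-bis(tert-butyldimethylsilyloxy)-5-(methoxymethoxy)-5-methyl-3-(propan-2-yl)cyclopenta-1,3-diene
Conditions: tBuMe2SiOTf (2.4 equiv), Et3N, CH2Cl2, −78 to 0 °C
Reagents that add atoms: tert-butyldimethylsilyl trifluoromethanesulfonate, CC(C)(C)[Si](C)(C)OS(=O)(=O)C(F)(F)F
Why: The enol hydroxyl is silylated, and a second silyl triflate effects soft vinylogous enolisation through the only remaining acidic (γ) hydrogens. The 5,5-disubstitution blocks 1,5-hydrogen shifts and slows dimerisation.

Step 12
Reactants: 15 (5R)-1,2-bis(tert-butyldimethylsilyloxy)-5-(methoxymethoxy)-5-methyl-3-(propan-2-yl)cyclopenta-1,3-diene; 16 1,3-dichloropropan-2-one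
Product: 17 (1S,5R,8R)-2-chloro-1,7-bis(tert-butyldimethylsilyloxy)-8-(methoxymethoxy)-8-methyl-6-(propan-2-yl)bicyclo[3.2.1]oct-6-en-3-one (both C2 epimers)
Conditions: Et3N (slow addition), (CF3)2CHOH, 0 °C
Reagents that add atoms: none
Why: [4+3] cycloaddition of the chloro-oxyallyl cation. Addition to the face syn to the C11 alkoxy group (the contrasteric preference of 5-alkoxycyclopentadienes, here also the smaller substituent) sets C10 and C12 relative to C11. The unsubstituted, more electrophilic terminus should bond first to unhindered C10 (the nucleophilic end of the dienol ether), so the chlorine-bearing carbon closes on C12 and marks C1.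

Step 13
Reactants: 17 (1S,5R,8R)-2-chloro-1,7-bis(tert-butyldimethylsilyloxy)-8-(methoxymethoxy)-8-methyl-6-(propan-2-yl)bicyclo[3.2.1]oct-6-en-3-one
Product: 18 (1S,5R,8R)-1,7-bis(tert-butyldimethylsilyloxy)-8-(methoxymethoxy)-8-methyl-6-(propan-2-yl)-3-(trimethylsilyloxy)bicyclo[3.2.1]octa-2,6-diene
Conditions: Zn (activated), Me3SiCl, NaI (cat.), THF–MeCN, 0 to 23 °C
Reagents that add atoms: chlorotrimethylsilane, C[Si](C)(C)Cl
Why: Reductive silylation of an α-halo ketone gives the enol ether only at the carbon that carried the halogen (C1=C8), the hindered position base would not enolise. Both chloride epimers converge, and loss of the C12 oxygen would need a bridgehead olefin.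

Step 14
Reactants: 18 (1S,5R,8R)-1,7-bis(tert-butyldimethylsilyloxy)-8-(methoxymethoxy)-8-methyl-6-(propan-2-yl)-3-(trimethylsilyloxy)bicyclo[3.2.1]octa-2,6-diene
Product: 20 2-[(1R,4S,5R)-3,4-bis(tert-butyldimethylsilyloxy)-4-formyl-5-(methoxymethoxy)-5-methyl-2-(propan-2-yl)cyclopent-2-en-1-yl]acetic acid, via C1 ketol 19 (not isolated)
Conditions: OsO4 (5 mol %), 4-methylmorpholine 4-oxide, acetone–H2O, 0 °C; then NaIO4, pH 7 buffer, 23 °C
Reagents that add atoms: 4-methylmorpholine 4-oxide, C[N+]1([O-])CCOCC1; sodium periodate, [Na+].[O-][I](=O)(=O)=O; water, O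
Why: Lemieux–Johnson-type cleavage of a silyl enol ether: osmylation of the exposed trisubstituted enol ether gives the C1 ketol, which periodate cleaves to the C1 aldehyde and C8 acid. The tetrasubstituted C13=C14 enol ether, flanked by two bridgeheads, should be too hindered to osmylate.

Step 15
Reactants: 20 2-[(1R,4S,5R)-3,4-bis(tert-butyldimethylsilyloxy)-4-formyl-5-(methoxymethoxy)-5-methyl-2-(propan-2-yl)cyclopent-2-en-1-yl]acetic acid; 6 (5S)-5-(methoxymethyl)-5-(triethylsilyloxy)cyclopent-1-en-1-yl trifluoromethanesulfonate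
Product: 22 2-[(1R,4S,5R)-3,4-bis(tert-butyldimethylsilyloxy)-4-{(S)-hydroxy[(5R)-5-(methoxymethyl)-5-(triethylsilyloxy)cyclopent-1-en-1-yl]methyl}-5-(methoxymethoxy)-5-methyl-2-(propan-2-yl)cyclopent-2-en-1-yl]acetic acid, via trimethylsilyl ester 21 (not isolated)
Conditions: MeC(OSiMe3)=NSiMe3 (1.1 equiv), THF, 23 °C; then 6, CrCl2 (4 equiv), NiCl2 (2 mol %), DMF, 23 °C; aq. citric acid
Reagents that add atoms: none
Why: Nozaki–Hiyama–Kishi coupling: the alkenylchromium species from the triflate adds only to the aldehyde, and the acid is masked in the flask as its silyl ester. Felkin–Anh addition anti to the C12–O bond, with the flat C13 enol ether carbon as the small substituent and quaternary C11 as the large one, should give the 1S carbinol.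

Step 16
Reactants: 22 2-[(1R,4S,5R)-3,4-bis(tert-butyldimethylsilyloxy)-4-{(S)-hydroxy[(5R)-5-(methoxymethyl)-5-(triethylsilyloxy)cyclopent-1-en-1-yl]methyl}-5-(methoxymethoxy)-5-methyl-2-(propan-2-yl)cyclopent-2-en-1-yl]acetic acid
Product: 24 (1S,2S,6R,9R)-1,8-bis(tert-butyldimethylsilyloxy)-9-(methoxymethoxy)-2-[(5R)-5-(methoxymethyl)-5-(triethylsilyloxy)cyclopent-1-en-1-yl]-9-methyl-7-(propan-2-yl)-3-oxabicyclo[4.2.1]non-7-en-4-one, via mixed anhydride 23 (not isolated)
Conditions: 2,4,6-Cl3C6H2COCl, Et3N, THF, 23 °C; then 4-(dimethylamino)pyridine, toluene, 60 °C, high dilution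
Reagents that add atoms: none
Why: Yamaguchi lactonisation; activation at the acyl carbon keeps the C1 configuration. The cis-1,3 arrangement on ring C holds the two ends together, so the bridged seven-membered lactone should close under basic conditions that spare the silyl enol ether.

Step 17
Reactants: 24 (1S,2S,6R,9R)-1,8-bis(tert-butyldimethylsilyloxy)-9-(methoxymethoxy)-2-[(5R)-5-(methoxymethyl)-5-(triethylsilyloxy)cyclopent-1-en-1-yl]-9-methyl-7-(propan-2-yl)-3-oxabicyclo[4.2.1]non-7-en-4-one; 25 1,1-dibromoethane
Product: 26 (1S,2S,4Z,6R,9R)-1,8-bis(tert-butyldimethylsilyloxy)-4-ethylidene-9-(methoxymethoxy)-2-[(5R)-5-(methoxymethyl)-5-(triethylsilyloxy)cyclopent-1-en-1-yl]-9-methyl-7-(propan-2-yl)-3-oxabicyclo[4.2.1]non-7-ene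
Conditions: TiCl4, TMEDA, Zn, PbCl2 (cat.), THF, 0 to 23 °C
Reagents that add atoms: none
Why: Takai–Utimoto alkylidenation of an ester carbonyl with a gem-dibromide-derived titanium reagent. It is non-basic and gives Z enol ethers (alkyl cis to the ring oxygen), and the lactone is the only carbonyl in 24.

Step 18
Reactants: 26 (1S,2S,4Z,6R,9R)-1,8-bis(tert-butyldimethylsilyloxy)-4-ethylidene-9-(methoxymethoxy)-2-[(5R)-5-(methoxymethyl)-5-(triethylsilyloxy)cyclopent-1-en-1-yl]-9-methyl-7-(propan-2-yl)-3-oxabicyclo[4.2.1]non-7-ene
Product: 27 (1E,3R,6S,7R,10R,11R,12S)-5-9-5 tricyclic ketone (C8 ketone; C1=C2 olefin with C12 cis to C6; C13=C14 tert-butyldimethylsilyl enol ether; 3-triethylsilyloxy; 3-methoxymethyl; 11-methoxymethoxy; 12-tert-butyldimethylsilyloxy; 7- and 11-methyl; 14-isopropyl)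
Conditions: toluene, iPr2NEt (0.5 equiv), base-washed silylated sealed tube, 150–170 °C
Reagents that add atoms: none
Why: Thermal aliphatic Claisen ([3,3]) rearrangement of the allyl vinyl ether held inside the oxepane: C6–C7 forms as C1–O breaks, driven by formation of the C8 carbonyl. The closest known reaction type is the Claisen ring expansion of 2-alkylidene cyclic ethers carrying an alkenyl group at the other ether carbon, which gives cycloalkenones two atoms larger. Ring B is not closed end to end; it grows from the seven-membered ether (oxygen out; C2, C6 and C7 in) through a six-atom array bridged by C9–C12. That tether can span C1 and C8 only if C12 is pseudo-axial on C1, which forces C12 cis to C6 in the new C1=C2 olefin and allows only a chair-like array; a boat array would move C9 away from C12, and the oxepane itself twists into a boat-like conformer to make the cyclopentenyl group axial. C6 is controlled by C1: suprafacial transfer across C1–C2=C6 with C12 inside turns 1S into 6S. C7 is controlled by the enol ether geometry: in the chair array the Z methyl is pseudo-axial and C7 becomes R. The selectivity needed is rearrangement ahead of acid-catalysed migration of the exocyclic enol ether into the ring or its hydrolysis; base-treated glass and the amine additive secure this, and sp3 C10 with the C13/C14 silyl enol ether keeps the substrate free of bridgehead-olefin strain.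

Step 19
Reactants: 27 (1E,3R,6S,7R,10R,11R,12S)-5-9-5 tricyclic ketone
Product: 28 (1E,3R,6S,7R,8S,10R,11R,12S)-5-9-5 tricyclic C8 alcohol (otherwise as 27)
Conditions: (R)-Me-CBS oxazaborolidine [(3aR)-1-methyl-3,3-diphenyltetrahydro-1H,3H-pyrrolo[1,2-c][1,3,2]oxazaborole] (1 equiv), catecholborane, toluene, −78 to −40 °C; MeOH, aq. NaOH
Reagents that add atoms: none
Why: Corey–Bakshi–Shibata reduction: the α-branched C7 side acts as the large group and the C9 methylene as the small one, so the R catalyst should deliver hydride to give 8S. Catecholborane at low temperature spares the olefin and the silyl enol ether.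

Step 20
Reactants: 28 (1E,3R,6S,7R,8S,10R,11R,12S)-5-9-5 tricyclic C8 alcohol
Product: 29 (1E,3R,6S,7R,8S,11R,12S)-5-9-5 tricyclic enone (C13 ketone; C10=C14 olefin; 8-hydroxy; 3-triethylsilyloxy; 11-methoxymethoxy; 12-tert-butyldimethylsilyloxy)
Conditions: Pd(OAc)2 (1.2 equiv), MeCN, 23 °C
Reagents that add atoms: none
Why: Saegusa–Ito oxidation: divalent palladium engages the silyl enol ether at C14 from the open face of ring C, where the C10 hydrogen is syn, so β-hydride elimination gives the ring C10=C14 enone. This is the thermodynamic enone, and any isopropylidene isomer should equilibrate to it.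

Step 21
Reactants: 29 (1E,3R,6S,7R,8S,11R,12S)-5-9-5 tricyclic enone
Product: 30 11-O-(methoxymethyl)brassicicene M
Conditions: aq. HF (48 %), MeCN, 0 to 23 °C
Reagents that add atoms: none
Why: Acidic fluoride desilylation removes the tertiary triethylsilyl and tert-butyldimethylsilyl ethers without alkoxide formation, avoiding retro-aldol at C11/C13; the MOM ether survives.

Step 22
Reactants: 30 11-O-(methoxymethyl)brassicicene M
Product: 31 brassicicene M
Conditions: ZnBr2, PrSH, CH2Cl2, 0 °C
Reagents that add atoms: none
Why: Lewis acid and thiol cleave the MOM acetal by thioacetal exchange within minutes at 0 °C, conditions known for tertiary MOM ethers and mild enough for the tertiary allylic alcohols and the α-ketol.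

## Compound list

1 | methyl 2-oxocyclopentane-1-carboxylate | COC(=O)C1CCCC1=O | starting material
2 | methyl (1R)-1-hydroxy-2-oxocyclopentane-1-carboxylate | COC(=O)[C@@]1(O)CCCC1=O | intermediate
3 | methyl (1R)-2-oxo-1-(triethylsilyloxy)cyclopentane-1-carboxylate | COC(=O)[C@@]1(O[Si](CC)(CC)CC)CCCC1=O | intermediate
4 | methyl (1R)-1-(triethylsilyloxy)-2-(trifluoromethylsulfonyloxy)cyclopent-2-ene-1-carboxylate | COC(=O)[C@@]1(O[Si](CC)(CC)CC)CCC=C1OS(=O)(=O)C(F)(F)F | intermediate
5 | (5S)-5-(hydroxymethyl)-5-(triethylsilyloxy)cyclopent-1-en-1-yl trifluoromethanesulfonate | OC[C@@]1(O[Si](CC)(CC)CC)CCC=C1OS(=O)(=O)C(F)(F)F | intermediate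
6 | (5S)-5-(methoxymethyl)-5-(triethylsilyloxy)cyclopent-1-en-1-yl trifluoromethanesulfonate | COC[C@@]1(O[Si](CC)(CC)CC)CCC=C1OS(=O)(=O)C(F)(F)F | intermediate
7 | 3-ethoxycyclopent-2-en-1-one | CCOC1=CC(=O)CC1 | starting material
8 | 3-ethoxy-1-(propan-2-yl)cyclopent-2-en-1-ol | CCOC1=CC(O)(C(C)C)CC1 | intermediate
9 | 3-(propan-2-yl)cyclopent-2-en-1-one | CC(C)C1=CC(=O)CC1 | intermediate
10 | rac-5-methyl-3-(propan-2-yl)cyclopent-2-en-1-one | CC(C)C1=CC(=O)C(C)C1 | intermediate
11 | (5R)-5-hydroxy-5-methyl-3-(propan-2-yl)cyclopent-2-en-1-one | CC(C)C1=CC(=O)[C@](C)(O)C1 | intermediate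
12 | (5R)-5-(methoxymethoxy)-5-methyl-3-(propan-2-yl)cyclopent-2-en-1-one | CC(C)C1=CC(=O)[C@](C)(OCOC)C1 | intermediate
13 | (5R)-2-hydroxy-5-(methoxymethoxy)-5-methyl-3-(propan-2-yl)cyclopent-3-en-1-one (C2 epimers) | CC(C)C1=C[C@@](C)(OCOC)C(=O)C1O | intermediate
14 | (5R)-2-hydroxy-5-(methoxymethoxy)-5-methyl-3-(propan-2-yl)cyclopent-2-en-1-one | CC(C)C1=C(O)C(=O)[C@](C)(OCOC)C1 | intermediate
15 | (5R)-1,2-bis(tert-butyldimethylsilyloxy)-5-(methoxymethoxy)-5-methyl-3-(propan-2-yl)cyclopenta-1,3-diene | CC(C)C1=C[C@@](C)(OCOC)C(O[Si](C)(C)C(C)(C)C)=C1O[Si](C)(C)C(C)(C)C | intermediate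
16 | 1,3-dichloropropan-2-one | ClCC(=O)CCl | starting material
17 | (1S,5R,8R)-2-chloro-1,7-bis(tert-butyldimethylsilyloxy)-8-(methoxymethoxy)-8-methyl-6-(propan-2-yl)bicyclo[3.2.1]oct-6-en-3-one (C2 epimers) | ClC1C(=O)C[C@@H]2C(C(C)C)=C(O[Si](C)(C)C(C)(C)C)[C@@]1(O[Si](C)(C)C(C)(C)C)[C@]2(C)OCOC | intermediate
18 | (1S,5R,8R)-1,7-bis(tert-butyldimethylsilyloxy)-8-(methoxymethoxy)-8-methyl-6-(propan-2-yl)-3-(trimethylsilyloxy)bicyclo[3.2.1]octa-2,6-diene | C[Si](C)(C)OC1=C[C@@]2(O[Si](C)(C)C(C)(C)C)C(O[Si](C)(C)C(C)(C)C)=C(C(C)C)[C@@H](C1)[C@@]2(C)OCOC | intermediate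
19 | (1S,5R,8R)-2-hydroxy-1,7-bis(tert-butyldimethylsilyloxy)-8-(methoxymethoxy)-8-methyl-6-(propan-2-yl)bicyclo[3.2.1]oct-6-en-3-one (C2 epimers) | OC1C(=O)C[C@@H]2C(C(C)C)=C(O[Si](C)(C)C(C)(C)C)[C@@]1(O[Si](C)(C)C(C)(C)C)[C@]2(C)OCOC | intermediate
20 | 2-[(1R,4S,5R)-3,4-bis(tert-butyldimethylsilyloxy)-4-formyl-5-(methoxymethoxy)-5-methyl-2-(propan-2-yl)cyclopent-2-en-1-yl]acetic acid | O=C[C@@]1(O[Si](C)(C)C(C)(C)C)C(O[Si](C)(C)C(C)(C)C)=C(C(C)C)[C@@H](CC(=O)O)[C@@]1(C)OCOC | intermediate
21 | trimethylsilyl ester of 20 | O=C[C@@]1(O[Si](C)(C)C(C)(C)C)C(O[Si](C)(C)C(C)(C)C)=C(C(C)C)[C@@H](CC(=O)O[Si](C)(C)C)[C@@]1(C)OCOC | intermediate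
22 | 2-[(1R,4S,5R)-3,4-bis(tert-butyldimethylsilyloxy)-4-{(S)-hydroxy[(5R)-5-(methoxymethyl)-5-(triethylsilyloxy)cyclopent-1-en-1-yl]methyl}-5-(methoxymethoxy)-5-methyl-2-(propan-2-yl)cyclopent-2-en-1-yl]acetic acid | COC[C@@]1(O[Si](CC)(CC)CC)CCC=C1[C@H](O)[C@@]1(O[Si](C)(C)C(C)(C)C)C(O[Si](C)(C)C(C)(C)C)=C(C(C)C)[C@@H](CC(=O)O)[C@@]1(C)OCOC | intermediate
23 | mixed anhydride of 22 with 2,4,6-trichlorobenzoic acid | COC[C@@]1(O[Si](CC)(CC)CC)CCC=C1[C@H](O)[C@@]1(O[Si](C)(C)C(C)(C)C)C(O[Si](C)(C)C(C)(C)C)=C(C(C)C)[C@@H](CC(=O)OC(=O)c2c(Cl)cc(Cl)cc2Cl)[C@@]1(C)OCOC | intermediate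
24 | (1S,2S,6R,9R)-1,8-bis(tert-butyldimethylsilyloxy)-9-(methoxymethoxy)-2-[(5R)-5-(methoxymethyl)-5-(triethylsilyloxy)cyclopent-1-en-1-yl]-9-methyl-7-(propan-2-yl)-3-oxabicyclo[4.2.1]non-7-en-4-one | COC[C@@]1(O[Si](CC)(CC)CC)CCC=C1[C@@H]2OC(=O)C[C@@H]3C(C(C)C)=C(O[Si](C)(C)C(C)(C)C)[C@@]2(O[Si](C)(C)C(C)(C)C)[C@]3(C)OCOC | intermediate
25 | 1,1-dibromoethane | CC(Br)Br | starting material
26 | (1S,2S,4Z,6R,9R)-1,8-bis(tert-butyldimethylsilyloxy)-4-ethylidene-9-(methoxymethoxy)-2-[(5R)-5-(methoxymethyl)-5-(triethylsilyloxy)cyclopent-1-en-1-yl]-9-methyl-7-(propan-2-yl)-3-oxabicyclo[4.2.1]non-7-ene (target numbering 1S,3R,10R,11R,12S) | COC[C@@]1(O[Si](CC)(CC)CC)CCC=C1[C@@H]2O/C(=C\C)C[C@@H]3C(C(C)C)=C(O[Si](C)(C)C(C)(C)C)[C@@]2(O[Si](C)(C)C(C)(C)C)[C@]3(C)OCOC | intermediate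
27 | (1E,3R,6S,7R,10R,11R,12S)-5-9-5 tricyclic C8 ketone with C13=C14 silyl enol ether | COC[C@@]1(O[Si](CC)(CC)CC)CC[C@@H]2/C1=C\[C@@]1(O[Si](C)(C)C(C)(C)C)C(O[Si](C)(C)C(C)(C)C)=C(C(C)C)[C@@H](CC(=O)[C@@H]2C)[C@@]1(C)OCOC | intermediate
28 | (1E,3R,6S,7R,8S,10R,11R,12S)-5-9-5 tricyclic C8 alcohol with C13=C14 silyl enol ether | COC[C@@]1(O[Si](CC)(CC)CC)CC[C@@H]2/C1=C\[C@@]1(O[Si](C)(C)C(C)(C)C)C(O[Si](C)(C)C(C)(C)C)=C(C(C)C)[C@@H](C[C@H](O)[C@@H]2C)[C@@]1(C)OCOC | intermediate
29 | (1E,3R,6S,7R,8S,11R,12S)-3-O-triethylsilyl-12-O-tert-butyldimethylsilyl-11-O-methoxymethyl brassicicene M | COC[C@@]1(O[Si](CC)(CC)CC)CC[C@@H]2/C1=C\[C@@]1(O[Si](C)(C)C(C)(C)C)C(=O)C(C(C)C)=C(C[C@H](O)[C@@H]2C)[C@@]1(C)OCOC | intermediate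
30 | 11-O-(methoxymethyl)brassicicene M | COC[C@@]1(O)CC[C@@H]2/C1=C\[C@@]1(O)C(=O)C(C(C)C)=C(C[C@H](O)[C@@H]2C)[C@@]1(C)OCOC | intermediate
31 | brassicicene M (1E,3R,6S,7R,8S,11R,12S) | COC[C@@]1(O)CC[C@@H]2/C1=C\[C@@]1(O)C(=O)C(C(C)C)=C(C[C@H](O)[C@@H]2C)[C@@]1(C)O | target

## Step count and least certain steps

Total step count: 22. Longest linear sequence: 17 steps (steps 6–22, from 7). The ring A branch (steps 1–5) joins in step 15.

Step 18 (key step). The exocyclic enol ether may migrate into the ring or hydrolyse on traces of acid before the shift, and the shift may be slow because ring A must pass close to the C13 silyloxy group in the endo-face array. Fallback (Tsuji–Trost closure of the same C6–C7 bond), setting out from 22: excess EtLi would turn the carboxyl into the C8 ethyl ketone F1, and methyl chloroformate with pyridine would give the allylic methyl carbonate F2. A zerovalent palladium catalyst (Pd2(dba)3 with a phosphine) and KN(SiMe3)2 at high dilution would ionise C1–O and let the C7 enolate attack C6, the less hindered allyl terminus, returning to the route at 27. Outer-sphere attack gives the same facial sense at C6 as the [3,3] shift, but C7 would rest on enolate geometry.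

Step 12. The chlorine may be delivered to C9 instead of C1, the stepwise path may stop at open-chain alkylation at C10 with loss of silicon, or addition anti to the alkoxy group may compete. Fallback (an ester-marked oxyallyl, for which charge and orbital control agree), setting out from 15: cycloaddition with the oxyallyl cation from methyl 4-chloro-3-oxobutanoate under the same amine and fluoro-alcohol conditions would give the C1 β-keto ester F3. Hydroxylation of its stabilised enolate (Cs2CO3, O2, P(OEt)3) would give the α-hydroxy β-keto ester F4, and saponification with spontaneous decarboxylation would return to the route at 19, which is cleaved with NaIO4 as in step 14.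

Step 15. Poor facial discrimination at the aldehyde (the C13 silyloxy group may not act as the small substituent) could favour the 1R carbinol. Fallback, setting out from the 1R hydroxy acid F5 (the C1 epimer of 22): Mitsunobu lactonisation (PPh3, diisopropyl azodicarboxylate, high dilution) closes the ring with inversion at C1 and returns to the route at 24.

Step 17. Lewis-acidic titanium species may cleave the MOM or silyl enol ether, and the lactone may give an E/Z mixture. Fallback (Julia–Kocienski alkylidenation of the lactone), setting out from 24: lithiated 2-(ethylsulfonyl)-1,3-benzothiazole would add to the carbonyl to give the lactol sulfone F6, and 1,8-diazabicyclo[5.4.0]undec-7-ene would induce rearrangement and elimination to return to the route at 26 (after separation from any E isomer).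

Step 19. The conformation of the nine-membered ring may override reagent control and expose the other carbonyl face, giving the 8R alcohol. Fallback, setting out from the 8R alcohol F7: Mitsunobu inversion with 4-nitrobenzoic acid would give the 8S ester F8, and K2CO3 in MeOH would return to the route at 28.

## Further compounds

F1 | step 18 | C8 ethyl ketone with free 1S carbinol (from 22) | COC[C@@]1(O[Si](CC)(CC)CC)CCC=C1[C@H](O)[C@@]1(O[Si](C)(C)C(C)(C)C)C(O[Si](C)(C)C(C)(C)C)=C(C(C)C)[C@@H](CC(=O)CC)[C@@]1(C)OCOC
F2 | step 18 | C1 methyl carbonate of F1 | COC[C@@]1(O[Si](CC)(CC)CC)CCC=C1[C@H](OC(=O)OC)[C@@]1(O[Si](C)(C)C(C)(C)C)C(O[Si](C)(C)C(C)(C)C)=C(C(C)C)[C@@H](CC(=O)CC)[C@@]1(C)OCOC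
F3 | step 12 | methyl (1S,5R,8R)-1,7-bis(tert-butyldimethylsilyloxy)-8-(methoxymethoxy)-8-methyl-3-oxo-6-(propan-2-yl)bicyclo[3.2.1]oct-6-ene-2-carboxylate | COC(=O)C1C(=O)C[C@@H]2C(C(C)C)=C(O[Si](C)(C)C(C)(C)C)[C@@]1(O[Si](C)(C)C(C)(C)C)[C@]2(C)OCOC
F4 | step 12 | 2-hydroxy derivative of F3 | COC(=O)C1(O)C(=O)C[C@@H]2C(C(C)C)=C(O[Si](C)(C)C(C)(C)C)[C@@]1(O[Si](C)(C)C(C)(C)C)[C@]2(C)OCOC
F5 | step 15 | 1R epimer of hydroxy acid 22 | COC[C@@]1(O[Si](CC)(CC)CC)CCC=C1[C@@H](O)[C@@]1(O[Si](C)(C)C(C)(C)C)C(O[Si](C)(C)C(C)(C)C)=C(C(C)C)[C@@H](CC(=O)O)[C@@]1(C)OCOC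
F6 | step 17 | lactol adduct of 24 with 2-(ethylsulfonyl)-1,3-benzothiazole | COC[C@@]1(O[Si](CC)(CC)CC)CCC=C1[C@@H]2OC(O)(C(C)S(=O)(=O)c4nc5ccccc5s4)C[C@@H]3C(C(C)C)=C(O[Si](C)(C)C(C)(C)C)[C@@]2(O[Si](C)(C)C(C)(C)C)[C@]3(C)OCOC
F7 | step 19 | 8R epimer of alcohol 28 | COC[C@@]1(O[Si](CC)(CC)CC)CC[C@@H]2/C1=C\[C@@]1(O[Si](C)(C)C(C)(C)C)C(O[Si](C)(C)C(C)(C)C)=C(C(C)C)[C@@H](C[C@@H](O)[C@@H]2C)[C@@]1(C)OCOC
F8 | step 19 | 8S 4-nitrobenzoate of 28 | COC[C@@]1(O[Si](CC)(CC)CC)CC[C@@H]2/C1=C\[C@@]1(O[Si](C)(C)C(C)(C)C)C(O[Si](C)(C)C(C)(C)C)=C(C(C)C)[C@@H](C[C@H](OC(=O)c3ccc(cc3)[N+](=O)[O-])[C@@H]2C)[C@@]1(C)OCOC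
A1 | alternative 1 | acyclic ynone (C3 methoxymethyl ketone tethered to the C1≡C2 alkyne on ring C) | COCC(=O)CC[C@@H]([C@@H](C)CO[Si](C)(C)C(C)(C)C)C#C[C@@]1(O[Si](CC)(CC)CC)C(=O)C(C(C)C)=C(C)[C@@]1(C)O[Si](CC)(CC)CC
A2 | alternative 1 | ring A–ring C dienone with C3 silyl ether | COC[C@@]1(O[Si](CC)(CC)CC)CC[C@@H]([C@@H](C)CO[Si](C)(C)C(C)(C)C)/C1=C\[C@@]1(O[Si](CC)(CC)CC)C(=O)C(C(C)C)=C(C)[C@@]1(C)O[Si](CC)(CC)CC
A3 | alternative 2 | keto aldehyde with open rings B and C | COC[C@@]1(O[Si](CC)(CC)CC)CC[C@@H]([C@@H](C)C=O)/C1=C\[C@@](O[Si](CC)(CC)CC)(C(=O)CC(C)C)[C@](C)(O[Si](CC)(CC)CC)C(C)=O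
A4 | alternative 2 | tris-silylated 5-9-5 skeleton with free C8 alcohol | COC[C@@]1(O[Si](CC)(CC)CC)CC[C@@H]2/C1=C\[C@@]1(O[Si](CC)(CC)CC)C(=O)C(C(C)C)=C(C[C@H](O)[C@@H]2C)[C@@]1(C)O[Si](CC)(CC)CC
A5 | alternative 3 | cyclononenone bearing the C13 enal | COC[C@@]1(O)CC[C@@H]2/C1=C\C(=O)[C@](C)(O[Si](CC)(CC)CC)/C(=C(\C=O)C(C)C)C[C@H](O[Si](C)(C)C(C)(C)C)[C@@H]2C
A6 | alternative 3 | target skeleton with C8 and C11 silyl ethers | COC[C@@]1(O)CC[C@@H]2/C1=C\[C@@]1(O)C(=O)C(C(C)C)=C(C[C@H](O[Si](C)(C)C(C)(C)C)[C@@H]2C)[C@@]1(C)O[Si](CC)(CC)CC
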